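## Analysis of the target

Target 28 is an achiral 2‑aryl‑1‑benzofuran. Ring A (the benzo ring) carries OH at C4 and C6 and a 1,1‑dimethylallyl (2‑methylbut‑3‑en‑2‑yl) group at C7. Ring B (the phenyl ring on C2) carries a prenyl group at C2', OMe at C3' and OH at C5'. There is no stereocentre and no configurable double bond, so every selectivity question is one of constitution: where the two C5 units sit and which of the four oxygens is methylated. The sensitive groups are three free phenols on electron‑rich rings, the trisubstituted prenyl alkene (acid, electrophiles), the 1,1‑dimethylallyl group next to 6‑OH (ring closure under acid or heat) and the electron‑rich furan C2=C3 bond. The difficulty is that both isoprenoid carbons sit at the most crowded sites: C7 lies between O1 and the C6 oxygen, and C2' lies between the biaryl bond and C3'‑OMe, where substitution of a 3,5‑dioxygenated arene does not go (it goes to C4' or C6'). The strategy rests on the fact that ring B, with C1' carbon‑bound and oxygen at C3' and C5', is the aromatised form of a 5‑substituted cyclohexane‑1,3‑dione. In the derived 3‑alkoxycyclohex‑2‑enone the kinetically acidic α' carbon is the future C2', the ketone oxygen the future O3' and the enol ether oxygen the future O5'.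

## Retrosynthetic reasoning

28 from 27: the three acetal C–O bonds on O4, O6 and O5' are cut last. Methoxymethyl (MOM) ethers survive alkoxide, hydroxide, hydride and amide bases, and one mild acid step then frees all three phenols while the methyl ether stays.

27 from 26: the O3'–CH3 bond is cut. Phenol 26 has only this one free OH, so the methylation needs no selectivity; the differentiation of O3' from O5' comes from the way ring B is made.

26 from 21 (through 23): ring B is taken back to a cyclohexenone by adding two hydrogens across C1'–C2'. In the forward direction a selenium group is placed on the α' carbon of 21 and the selenoxide eliminates toward the ring hydrogen; the dienone formed is a tautomer of 26. The dehydrogenation must spare two isolated alkenes, which rules out quinone or metal dehydrogenation as the first choice.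

21 from 19 and 2: the C2'–CH2 bond is cut. In 19 the only kinetically acidic CH2 lies between the carbonyl and the carbon bearing the benzofuran, so enolate chemistry places the prenyl group of bromide 2 exactly where arene chemistry would not.

19 from 18: the enol ether O–C bond is cut. Dione 18 is symmetric, so only one enol ether can form; its oxygen is protected with the same group as the ring A phenols.

18 from 13 and 14 (key disconnection): two C–C bonds of ring B are cut, the one from C1' to the malonate carbon and the one between the former acetyl methyl carbon and a malonate carbonyl. Here ring B has only the biaryl carbon fixed, and a single condensation of enone 13 with dimethyl malonate 14 closes the carbocycle and leaves a symmetric dione.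

13 from 11 and 12, and 11 from 9 through 10: the enone C=C bond is cut to aldehyde 11 and ylide 12; the aldehyde comes from ester 9 by reduction to alcohol 10 and re‑oxidation. These are redox and olefination steps without selectivity issues.

9 from 6 and 7: the furan bonds O1–C2 and C2–C3 are cut, which leads to salicylaldehyde 6 and ethyl bromoacetate 7. All ring A substituents are already in place in 6.

6 from 5, 5 from 3, 3 from 1 and 2: the two MOM groups are removed and the aryl–C(quaternary) bond at the future C7 is reconnected to oxygen as a prenyl ether (Claisen transform). The ether is placed on the future O6 (the 4‑oxygen of aldehyde 1) and not on the future O1. In 3 the carbon para to that oxygen carries the formyl group and the two ortho carbons are equivalent, so the rearrangement has one outcome. A prenyl ether on the future O1 would have an open para position, to which the group could travel by a second [3,3] shift as a linear prenyl group.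

## Alternatives that were turned down

Alternative 1: Ring A is cut at C3a–C4 and traced to a furan that already carries ring B and, on its other α‑carbon, the acyl Meldrum's acid chain of A2.
- Key step: heating A2 would unmask acylketene A3, whose ketene carbon must bond to the furan β‑carbon; tautomerisation then gives the 4,6‑dihydroxybenzofuran A1, the 5'‑O‑silyl ether of 28.
- For: the oxygens of ring A and the C7 substituent are fixed by connectivity, so there is no rearrangement question at all. On this point it is stronger than the chosen route. A1 is also one desilylation from the target.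
- Against: ring B must be supplied as a finished arene with the prenyl group between the furan bond and OMe, so the hardest regiochemical problem is handed back to arene substitution. The closure has to use the less nucleophilic β‑position of a furan and pass through a non‑aromatic intermediate, next to a carbon with a quaternary substituent. The ketene can also be captured by the phenols of product already formed.
- Comparison: the step count is not lower once the ring B arene and A2 are made. The chosen route offers a ring B whose substitution pattern follows from enolate acidity and a key step of an old, dependable type.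

Alternative 2: The benzofuran C3–C3a bond is cut and the five‑membered ring is traced to the pyranone of flavanone A5.
- Key step: a hypervalent iodine oxidant with acid in an orthoester medium would attack the enol ether of A5 at its α‑carbon; ring A shifts from the carbonyl carbon to that carbon and the ring contracts to the trans‑dihydrobenzofuran ester A4.
- For: flavanones are assembled convergently from two simple aromatic pieces, the ring contraction is an established reaction of flavanones, and the relative configuration of A4 is irrelevant.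
- Against: A4 is not yet a benzofuran. The ester carbon has to be removed again and C2–C3 dehydrogenated, and three allyl ethers cleaved. The oxidant is an electrophile toward the prenyl alkene, the allyl ethers and the electron‑rich rings, under acid. The aldehyde needed for A5 is once more the 2‑prenyl‑3‑methoxy arene.
- Comparison: it is stronger in convergence. The chosen route avoids building in a carbon that is later excised, needs no electrophilic oxidant at room temperature in the presence of the alkenes, and makes the ring B pattern instead of presupposing it.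

Alternative 3: The furan O1–C2 bond is cut, leading to E‑stilbene A7, whose only free phenol is the future O1.
- Key step: a hypervalent iodine oxidant would join that oxygen to the stilbene carbon bearing ring B with loss of two hydrogens, giving tris‑silyl ether A6.
- For: it is the shortest and most convergent plan, it follows the likely biogenesis, and the final fluoride deprotection is gentler than the acid used in the chosen route.
- Against: both arenes of A7 must be complete beforehand, so the prenyl at C2' is again an unsolved arene substitution. The free phenol sits on a very electron‑rich ring with an open para carbon, where the oxidant can dearomatise instead of cyclising. The attacking oxygen is flanked by the 1,1‑dimethylallyl group and the receiving carbon carries an ortho‑prenylated, twisted aryl ring.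
- Comparison: if A7 were in hand it would win on step count. The chosen route replaces an uncertain oxidative C–O closure and an open regiochemical problem by carbonyl condensations with predictable site selectivity.

Key step: step 8

Remark on the chemistry: the future ring B carries stereocentres in compounds 15–17 and 19–24; they are handled as racemates (21 and 23 in the expected relative configuration) because the aromatisation in step 12 removes all of them.

Abbreviations: MOM = methoxymethyl; Bzf = the 4,6‑bis(methoxymethoxy)‑7‑(2‑methylbut‑3‑en‑2‑yl)‑1‑benzofuran‑2‑yl group.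

## Route

Step 1
Reactants: 1 2,4,6‑trihydroxybenzaldehyde; 2 prenyl bromide (1‑bromo‑3‑methylbut‑2‑ene, 0.95 equiv)
Product: 3 2,6‑dihydroxy‑4‑[(3‑methylbut‑2‑en‑1‑yl)oxy]benzaldehyde
Conditions: K2CO3 (1.0 equiv), DMF, 0 °C → rt
Reagents that add atoms: none
Why: Williamson etherification: the 4‑OH of 1 is para to the formyl group, not hydrogen‑bonded and the most acidic, so one equivalent of K2CO3 ionises it alone and the phenoxide reacts with the primary allylic bromide on oxygen in DMF; a slight deficit of 2 limits double alkylation.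

Step 2
Reactants: 3 2,6‑dihydroxy‑4‑[(3‑methylbut‑2‑en‑1‑yl)oxy]benzaldehyde
Product: 5 2,4,6‑trihydroxy‑3‑(2‑methylbut‑3‑en‑2‑yl)benzaldehyde, via cyclohexadienone 4 (not isolated)
Conditions: EtOH–H2O (4:1), 130 °C, sealed tube, under argon
Reagents that add atoms: none
Why: Aromatic Claisen rearrangement ([3,3] shift of the aryl prenyl ether): the two ortho carbons of 3 are equivalent and the para carbon carries the formyl group, so the inverted C5 unit can only arrive at C3 and a following Cope shift has no position from which a phenol could form; the protic medium accelerates the shift and the enolisation of dienone 4 to 5.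

Step 3
Reactants: 5 2,4,6‑trihydroxy‑3‑(2‑methylbut‑3‑en‑2‑yl)benzaldehyde
Product: 6 2‑hydroxy‑4,6‑bis(methoxymethoxy)‑3‑(2‑methylbut‑3‑en‑2‑yl)benzaldehyde
Conditions: MOMCl (2.1 equiv), iPr2NEt, CH2Cl2, 0 °C
Reagents that add atoms: chloromethyl methyl ether, COCCl
Why: Selective acetal etherification: the 4‑OH (most acidic) and the unhindered 6‑OH react, whereas the 2‑OH lies between the formyl group and the quaternary carbon and stays in the hydrogen bond to C=O, the usual outcome for 3‑alkylated 2,4,6‑trihydroxyaryl carbonyl compounds.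

Step 4
Reactants: 6 2‑hydroxy‑4,6‑bis(methoxymethoxy)‑3‑(2‑methylbut‑3‑en‑2‑yl)benzaldehyde; 7 ethyl bromoacetate
Product: 9 ethyl 4,6‑bis(methoxymethoxy)‑7‑(2‑methylbut‑3‑en‑2‑yl)‑1‑benzofuran‑2‑carboxylate, via aryloxyacetate 8 (not isolated)
Conditions: K2CO3, DMF, 90 °C
Reagents that add atoms: none
Why: Rap–Stoermer‑type benzofuran synthesis: O‑alkylation of the phenoxide gives aryloxyacetate 8, whose ester enolate adds to the neighbouring formyl group (intramolecular aldol, five‑membered ring) and loses water to the aromatic furan; MOM ethers and the alkene are inert to carbonate.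

Step 5
Reactants: 9 ethyl 4,6‑bis(methoxymethoxy)‑7‑(2‑methylbut‑3‑en‑2‑yl)‑1‑benzofuran‑2‑carboxylate
Product: 10 Bzf‑methanol
Conditions: LiAlH4, THF, 0 °C
Reagents that add atoms: none
Why: Hydride reduction of the ester to the primary alcohol; acetals, the furan and the isolated alkene are not touched by LiAlH4 at 0 °C.

Step 6
Reactants: 10 Bzf‑methanol
Product: 11 Bzf‑carbaldehyde
Conditions: MnO2, CH2Cl2, rt
Reagents that add atoms: none
Why: MnO2 oxidises the hetaryl carbinol (a benzylic‑type alcohol) selectively to the aldehyde without over‑oxidation and without affecting the alkene.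

Step 7
Reactants: 11 Bzf‑carbaldehyde; 12 1‑(triphenyl‑λ5‑phosphanylidene)propan‑2‑one
Product: 13 (3E)‑4‑Bzf‑but‑3‑en‑2‑one
Conditions: toluene, 90 °C
Reagents that add atoms: none
Why: Wittig olefination with a ketone‑stabilised ylide, which gives the E‑enone; nothing else in 11 reacts with the ylide.

Step 8
Reactants: 13 (3E)‑4‑Bzf‑but‑3‑en‑2‑one; 14 dimethyl malonate
Product: 18 5‑Bzf‑cyclohexane‑1,3‑dione, via Michael adduct 15 (not isolated), via cyclic keto ester 16 (not isolated), via keto acid 17 (not isolated)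
Conditions: NaOMe, MeOH, reflux; then 2 M NaOH (aq), reflux; then AcOH to pH 4, 70 °C
Reagents that add atoms: none
Why: The methoxide‑generated malonate anion adds in 1,4‑fashion to the enone carbon attached to the benzofuran (future C1') to give 15; proton transfer then gives the methyl ketone enolate, which attacks one malonate ester in a Claisen (Dieckmann‑type) condensation, and the resulting β‑dicarbonyl 16 is deprotonated irreversibly, which pulls the reversible addition and closure forward. Hydroxide then saponifies the remaining ester, and acidification to pH 4 liberates β‑keto acid 17, which loses CO2 through the usual cyclic transition state to give 18. The closest known reaction type is the dimedone synthesis and its use for 5‑aryl‑ and 5‑(2‑furyl)cyclohexane‑1,3‑diones from arylidene acetones. The ring closes in the 6‑(enolendo)‑exo‑trig mode. No stereocentre survives: the centres of 15–17 are transient and 18 has a mirror plane through C2 and C5. The step needs 1,4‑ and not 1,2‑addition, which the soft, stabilised nucleophile and the reversibility of carbonyl addition secure, and it needs attack at the side‑chain carbon and not at the furan, which holds because addition to the ring would cost the heteroaromatic stabilisation. Only the methyl group can reach an ester through a six‑membered transition state (the α‑CH2 would close a four‑membered ring), so a single carbocycle results. The MOM ethers and both alkenes are inert to alkoxide and hydroxide, and the acetate‑buffered decarboxylation is mild enough to keep the acetals.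

Step 9
Reactants: 18 5‑Bzf‑cyclohexane‑1,3‑dione
Product: 19 5‑Bzf‑3‑(methoxymethoxy)cyclohex‑2‑en‑1‑one
Conditions: MOMCl, iPr2NEt, CH2Cl2, 0 °C
Reagents that add atoms: chloromethyl methyl ether, COCCl
Why: O‑Alkylation of the dione enolate by the hard alkoxymethyl chloride gives the vinylogous ester; because 18 has a mirror plane both oxygens are equivalent and only one enol ether can form (C5 becomes a stereocentre, racemic).

Step 10
Reactants: 19 5‑Bzf‑3‑(methoxymethoxy)cyclohex‑2‑en‑1‑one; 2 prenyl bromide
Product: 21 trans‑5‑Bzf‑3‑(methoxymethoxy)‑6‑(3‑methylbut‑2‑en‑1‑yl)cyclohex‑2‑en‑1‑one, via lithium dienolate 20 (not isolated)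
Conditions: LiN(iPr)2, THF, −78 °C; then 2, DMPU, −78 → −20 °C
Reagents that add atoms: none
Why: Stork–Danheiser‑type kinetic alkylation: LiN(iPr)2 removes an α' proton at C6 (not the vinylogous γ proton at C4) to give cross‑conjugated dienolate 20, which is alkylated by the allylic bromide anti to the C5 substituent (trans, racemic); C6 is the future C2'.

Step 11
Reactants: 21 trans‑5‑Bzf‑3‑(methoxymethoxy)‑6‑(3‑methylbut‑2‑en‑1‑yl)cyclohex‑2‑en‑1‑one
Product: 23 5‑Bzf‑3‑(methoxymethoxy)‑6‑(3‑methylbut‑2‑en‑1‑yl)‑6‑(phenylselanyl)cyclohex‑2‑en‑1‑one, via lithium enolate 22 (not isolated)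
Conditions: LiN(iPr)2, THF, −78 °C; then PhSeCl (1.05 equiv), −78 °C
Reagents that add atoms: benzeneselenenyl chloride, Cl[Se]c1ccccc1
Why: α‑Selenenylation of a ketone enolate: the second kinetic deprotonation again takes place at C6, and the selenium electrophile should enter anti to the C5 benzofuranyl group, which places selenium syn to H‑5 as the later elimination requires; at −78 °C the enolate reacts much faster than the alkenes.

Step 12
Reactants: 23 5‑Bzf‑3‑(methoxymethoxy)‑6‑(3‑methylbut‑2‑en‑1‑yl)‑6‑(phenylselanyl)cyclohex‑2‑en‑1‑one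
Product: 26 3‑Bzf‑5‑(methoxymethoxy)‑2‑(3‑methylbut‑2‑en‑1‑yl)phenol, via selenoxide 24 (not isolated), via dienone 25 (not isolated)
Conditions: mCPBA (1.0 equiv), CH2Cl2, −78 °C; then iPr2NH, −78 °C → rt
Reagents that add atoms: none
Why: Selenoxide syn‑elimination: oxidation at selenium is much faster than epoxidation at −78 °C and gives 24, which on warming loses PhSeOH across C5–C6 to dienone 25; this tautomerises under amine catalysis to phenol 26, the ketone oxygen becoming the 3'‑OH and both ring stereocentres disappearing, while the amine also intercepts the selenenic acid.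

Step 13
Reactants: 26 3‑Bzf‑5‑(methoxymethoxy)‑2‑(3‑methylbut‑2‑en‑1‑yl)phenol
Product: 27 2‑[3‑methoxy‑5‑(methoxymethoxy)‑2‑(3‑methylbut‑2‑en‑1‑yl)phenyl]‑4,6‑bis(methoxymethoxy)‑7‑(2‑methylbut‑3‑en‑2‑yl)‑1‑benzofuran
Conditions: MeI, K2CO3, acetone, 40 °C
Reagents that add atoms: iodomethane, CI
Why: Williamson methylation of the only free phenol; no selectivity is needed because the 5'‑oxygen still carries its MOM group.

Step 14
Reactants: 27 2‑[3‑methoxy‑5‑(methoxymethoxy)‑2‑(3‑methylbut‑2‑en‑1‑yl)phenyl]‑4,6‑bis(methoxymethoxy)‑7‑(2‑methylbut‑3‑en‑2‑yl)‑1‑benzofuran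
Product: 28 2‑[5‑hydroxy‑3‑methoxy‑2‑(3‑methylbut‑2‑en‑1‑yl)phenyl]‑7‑(2‑methylbut‑3‑en‑2‑yl)‑1‑benzofuran‑4,6‑diol
Conditions: HCl (3 M aq)–MeOH (1:4), 40 °C
Reagents that add atoms: none
Why: Acid‑catalysed transacetalisation of the three aryl MOM ethers to methanol; the methyl ether is stable, the prenyl group has no neighbouring OH with which it could cyclise, and the mild temperature should spare the monosubstituted alkene next to 6‑OH.

## Compound list

1 | 2,4,6‑trihydroxybenzaldehyde | O=Cc1c(O)cc(O)cc1O | starting material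
2 | prenyl bromide (1‑bromo‑3‑methylbut‑2‑ene) | CC(C)=CCBr | starting material
3 | 2,6‑dihydroxy‑4‑[(3‑methylbut‑2‑en‑1‑yl)oxy]benzaldehyde | O=Cc1c(O)cc(OCC=C(C)C)cc1O | intermediate
4 | 2,6‑dihydroxy‑3‑(2‑methylbut‑3‑en‑2‑yl)‑4‑oxocyclohexa‑1,5‑diene‑1‑carbaldehyde (racemic, not isolated) | O=CC1=C(O)C(C(C)(C)C=C)C(=O)C=C1O | intermediate
5 | 2,4,6‑trihydroxy‑3‑(2‑methylbut‑3‑en‑2‑yl)benzaldehyde | O=Cc1c(O)cc(O)c(C(C)(C)C=C)c1O | intermediate
6 | 2‑hydroxy‑4,6‑bis(methoxymethoxy)‑3‑(2‑methylbut‑3‑en‑2‑yl)benzaldehyde | O=Cc1c(OCOC)cc(OCOC)c(C(C)(C)C=C)c1O | intermediate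
7 | ethyl bromoacetate | CCOC(=O)CBr | starting material
8 | ethyl 2‑[2‑formyl‑3,5‑bis(methoxymethoxy)‑6‑(2‑methylbut‑3‑en‑2‑yl)phenoxy]acetate (not isolated) | CCOC(=O)COc1c(C=O)c(OCOC)cc(OCOC)c1C(C)(C)C=C | intermediate
9 | ethyl 4,6‑bis(methoxymethoxy)‑7‑(2‑methylbut‑3‑en‑2‑yl)‑1‑benzofuran‑2‑carboxylate | CCOC(=O)c1cc2c(OCOC)cc(OCOC)c(C(C)(C)C=C)c2o1 | intermediate
10 | Bzf‑methanol | OCc1cc2c(OCOC)cc(OCOC)c(C(C)(C)C=C)c2o1 | intermediate
11 | Bzf‑carbaldehyde | O=Cc1cc2c(OCOC)cc(OCOC)c(C(C)(C)C=C)c2o1 | intermediate
12 | 1‑(triphenyl‑λ5‑phosphanylidene)propan‑2‑one | CC(=O)C=P(c1ccccc1)(c1ccccc1)c1ccccc1 | starting material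
13 | (3E)‑4‑Bzf‑but‑3‑en‑2‑one | CC(=O)/C=C/c1cc2c(OCOC)cc(OCOC)c(C(C)(C)C=C)c2o1 | intermediate
14 | dimethyl malonate | COC(=O)CC(=O)OC | starting material
15 | dimethyl 2‑(1‑Bzf‑3‑oxobutyl)propanedioate (racemic, not isolated) | COC(=O)C(C(=O)OC)C(CC(C)=O)c1cc2c(OCOC)cc(OCOC)c(C(C)(C)C=C)c2o1 | intermediate
16 | methyl 6‑Bzf‑2,4‑dioxocyclohexane‑1‑carboxylate (racemic diastereomer mixture, present as its sodium enolate, not isolated) | COC(=O)C1C(=O)CC(=O)CC1c1cc2c(OCOC)cc(OCOC)c(C(C)(C)C=C)c2o1 | intermediate
17 | 6‑Bzf‑2,4‑dioxocyclohexane‑1‑carboxylic acid (racemic diastereomer mixture, not isolated) | OC(=O)C1C(=O)CC(=O)CC1c1cc2c(OCOC)cc(OCOC)c(C(C)(C)C=C)c2o1 | intermediate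
18 | 5‑Bzf‑cyclohexane‑1,3‑dione | O=C1CC(=O)CC(C1)c1cc2c(OCOC)cc(OCOC)c(C(C)(C)C=C)c2o1 | intermediate
19 | 5‑Bzf‑3‑(methoxymethoxy)cyclohex‑2‑en‑1‑one (racemic) | COCOC1=CC(=O)CC(C1)c1cc2c(OCOC)cc(OCOC)c(C(C)(C)C=C)c2o1 | intermediate
20 | lithium 5‑Bzf‑3‑(methoxymethoxy)cyclohexa‑1,3‑dien‑1‑olate (racemic, not isolated) | [Li+].[O-]C1=CC(c2cc3c(OCOC)cc(OCOC)c(C(C)(C)C=C)c3o2)CC(OCOC)=C1 | intermediate
21 | trans‑5‑Bzf‑3‑(methoxymethoxy)‑6‑(3‑methylbut‑2‑en‑1‑yl)cyclohex‑2‑en‑1‑one (racemic, relative configuration drawn) | COCOC1=CC(=O)[C@H](CC=C(C)C)[C@H](C1)c1cc2c(OCOC)cc(OCOC)c(C(C)(C)C=C)c2o1 | intermediate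
22 | lithium 5‑Bzf‑3‑(methoxymethoxy)‑6‑(3‑methylbut‑2‑en‑1‑yl)cyclohexa‑1(6),2‑dien‑1‑olate (racemic, not isolated) | [Li+].[O-]C1=C(CC=C(C)C)C(c2cc3c(OCOC)cc(OCOC)c(C(C)(C)C=C)c3o2)CC(OCOC)=C1 | intermediate
23 | 5‑Bzf‑3‑(methoxymethoxy)‑6‑(3‑methylbut‑2‑en‑1‑yl)‑6‑(phenylselanyl)cyclohex‑2‑en‑1‑one (racemic, selenium trans to Bzf, relative configuration drawn) | COCOC1=CC(=O)[C@](CC=C(C)C)([Se]c2ccccc2)[C@H](C1)c1cc2c(OCOC)cc(OCOC)c(C(C)(C)C=C)c2o1 | intermediate
24 | 6‑(benzeneseleninyl)‑5‑Bzf‑3‑(methoxymethoxy)‑6‑(3‑methylbut‑2‑en‑1‑yl)cyclohex‑2‑en‑1‑one (racemic, mixture at selenium, not isolated) | COCOC1=CC(=O)[C@](CC=C(C)C)([Se](=O)c2ccccc2)[C@H](C1)c1cc2c(OCOC)cc(OCOC)c(C(C)(C)C=C)c2o1 | intermediate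
25 | 3‑Bzf‑5‑(methoxymethoxy)‑2‑(3‑methylbut‑2‑en‑1‑yl)cyclohexa‑2,5‑dien‑1‑one (not isolated) | COCOC1=CC(=O)C(CC=C(C)C)=C(C1)c1cc2c(OCOC)cc(OCOC)c(C(C)(C)C=C)c2o1 | intermediate
26 | 3‑Bzf‑5‑(methoxymethoxy)‑2‑(3‑methylbut‑2‑en‑1‑yl)phenol | COCOc1cc(O)c(CC=C(C)C)c(c1)-c1cc2c(OCOC)cc(OCOC)c(C(C)(C)C=C)c2o1 | intermediate
27 | 2‑[3‑methoxy‑5‑(methoxymethoxy)‑2‑(3‑methylbut‑2‑en‑1‑yl)phenyl]‑4,6‑bis(methoxymethoxy)‑7‑(2‑methylbut‑3‑en‑2‑yl)‑1‑benzofuran | COCOc1cc(OC)c(CC=C(C)C)c(c1)-c1cc2c(OCOC)cc(OCOC)c(C(C)(C)C=C)c2o1 | intermediate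
28 | 2‑[5‑hydroxy‑3‑methoxy‑2‑(3‑methylbut‑2‑en‑1‑yl)phenyl]‑7‑(2‑methylbut‑3‑en‑2‑yl)‑1‑benzofuran‑4,6‑diol | C=CC(C)(C)c1c(O)cc(O)c2cc(-c3cc(O)cc(OC)c3CC=C(C)C)oc12 | target

## Step count and least certain steps

Total: 14 steps. Longest linear sequence: 14 steps (from 1; compounds 2, 7, 12 and 14 are purchased).

Step 8 (key step). The conjugate addition may stall or revert, because the acceptor carbon is the end of a donor‑substituted hetaryl system and the ring closure is slow; the enone would then be consumed by self‑condensation through its own methyl ketone enolate. Some loss of MOM groups during the acidification is the second risk. Fallback: reverse the polarity of the first bond. Starting from aldehyde 11, Knoevenagel condensation with 14 (piperidine, AcOH, toluene, reflux with removal of water) gives the much more electrophilic dimethyl 2‑(Bzf‑methylidene)propanedioate F1. Addition of the lithium enolate of acetone (acetone added to LiN(iPr)2, THF, −78 °C) to F1 gives 15 as an isolated compound, which is then closed, saponified and decarboxylated as in step 8, so the route is rejoined at 15 and continues to 18.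

Step 1. Double alkylation and C‑alkylation of the ambident phloroglucinol‑type anion may cut the amount of mono‑ether. Fallback from 1: protection first (MOMCl, 2 equiv, iPr2NEt) to 2‑hydroxy‑4,6‑bis(methoxymethoxy)benzaldehyde F2, then etherification of the remaining OH with 2 (K2CO3, DMF) to 4,6‑bis(methoxymethoxy)‑2‑[(3‑methylbut‑2‑en‑1‑yl)oxy]benzaldehyde F3. A Claisen rearrangement of F3 catalysed by Eu(fod)3, europium tris(6,6,7,7,8,8,8‑heptafluoro‑2,2‑dimethyloctane‑3,5‑dionate), in CHCl3 at 40–50 °C returns to the route at 6, bypassing 3 and 5. The price is that the para position of F3 is open, so the reaction has to be stopped after the first [3,3] shift.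

Step 2. At 130 °C the prenyl ether of an acidic phenol may ionise and lose the C5 unit, and the product, which has two acidic OH groups next to the new group, may react further (closure of an OH onto the vinyl group, abnormal Claisen shift). Fallback from 3: move the rearrangement to the benzofuran stage, where no acidic phenol is present.
- Annulation of 3 with one equivalent of 7 (K2CO3, DMF) gives ethyl 4‑hydroxy‑6‑[(3‑methylbut‑2‑en‑1‑yl)oxy]‑1‑benzofuran‑2‑carboxylate F4.
- MOMCl and iPr2NEt give ethyl 4‑(methoxymethoxy)‑6‑[(3‑methylbut‑2‑en‑1‑yl)oxy]‑1‑benzofuran‑2‑carboxylate F5.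
- Heating in N,N‑diethylaniline at 180 °C gives ethyl 6‑hydroxy‑4‑(methoxymethoxy)‑7‑(2‑methylbut‑3‑en‑2‑yl)‑1‑benzofuran‑2‑carboxylate F6. C7 is favoured over C5 by the higher π‑bond order of C6–C7 in benzofurans and by the MOM group flanking C5; the para carbon is the ring fusion.
- MOMCl then gives 9, where the route is rejoined.

Step 10. C‑Alkylation next to the carbon that bears the bulky benzofuranyl group may be slow, so that proton exchange between enolate 20 and product leads to double alkylation and recovered 19, or oxygen is alkylated. Fallback from 19: trap enolate 20 on oxygen with 3‑methylbut‑2‑en‑1‑yl chloroformate to give 3‑Bzf‑5‑(methoxymethoxy)cyclohexa‑1,5‑dien‑1‑yl 3‑methylbut‑2‑en‑1‑yl carbonate F7. Tsuji‑type decarboxylative allylation with Pd(PPh3)4 (zerovalent palladium, THF, rt) then regenerates the enolate under neutral conditions next to a π‑prenyl complex, which is attacked at its unsubstituted terminus, and the route is rejoined at 21.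

Step 12 (with step 11). The selenoxide may eliminate toward the allylic CH2 of the prenyl group instead of toward H‑5, above all if selenium entered cis to the benzofuranyl group in step 11; the exocyclic dienone formed that way does not tautomerise to the phenol. Addition of the selenenic acid to the prenyl alkene is the second risk. Fallback from 21, replacing steps 11 and 12: LiN(iPr)2 and Me3SiCl (THF, −78 °C) give the silyl dienol ether [5‑Bzf‑3‑(methoxymethoxy)‑6‑(3‑methylbut‑2‑en‑1‑yl)cyclohexa‑1(6),2‑dien‑1‑yl]oxy(trimethyl)silane F8, a cyclohexa‑1,3‑diene. DDQ with 2,6‑lutidine in benzene at 0 °C dehydrogenates it to the aryl silyl ether [3‑Bzf‑5‑(methoxymethoxy)‑2‑(3‑methylbut‑2‑en‑1‑yl)phenoxy](trimethyl)silane F9; hydride loss from either ring CH leads to the same arene. K2CO3 in MeOH then gives 26.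

Step 14. Before the third acetal is cleaved, the acid may add water, methanol or HCl to the prenyl alkene, or close the 6‑OH onto the 1,1‑dimethylallyl group. Fallback from 27: ZnBr2 and propane‑1‑thiol in CH2Cl2 at 0 °C, in which the Lewis acid activates the acetal and the thiol takes over the methoxymethyl group, so that no Brønsted acid is present; this leads directly to 28.

## Further compounds

F1 | step 8 | dimethyl 2‑(Bzf‑methylidene)propanedioate | COC(=O)C(=Cc1cc2c(OCOC)cc(OCOC)c(C(C)(C)C=C)c2o1)C(=O)OC
F2 | step 1 | 2‑hydroxy‑4,6‑bis(methoxymethoxy)benzaldehyde | O=Cc1c(O)cc(OCOC)cc1OCOC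
F3 | step 1 | 4,6‑bis(methoxymethoxy)‑2‑[(3‑methylbut‑2‑en‑1‑yl)oxy]benzaldehyde | O=Cc1c(OCC=C(C)C)cc(OCOC)cc1OCOC
F4 | step 2 | ethyl 4‑hydroxy‑6‑[(3‑methylbut‑2‑en‑1‑yl)oxy]‑1‑benzofuran‑2‑carboxylate | CCOC(=O)c1cc2c(O)cc(OCC=C(C)C)cc2o1
F5 | step 2 | ethyl 4‑(methoxymethoxy)‑6‑[(3‑methylbut‑2‑en‑1‑yl)oxy]‑1‑benzofuran‑2‑carboxylate | CCOC(=O)c1cc2c(OCOC)cc(OCC=C(C)C)cc2o1
F6 | step 2 | ethyl 6‑hydroxy‑4‑(methoxymethoxy)‑7‑(2‑methylbut‑3‑en‑2‑yl)‑1‑benzofuran‑2‑carboxylate | CCOC(=O)c1cc2c(OCOC)cc(O)c(C(C)(C)C=C)c2o1
F7 | step 10 | 3‑Bzf‑5‑(methoxymethoxy)cyclohexa‑1,5‑dien‑1‑yl 3‑methylbut‑2‑en‑1‑yl carbonate (racemic) | CC(C)=CCOC(=O)OC1=CC(c2cc3c(OCOC)cc(OCOC)c(C(C)(C)C=C)c3o2)CC(OCOC)=C1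
F8 | step 12 | [5‑Bzf‑3‑(methoxymethoxy)‑6‑(3‑methylbut‑2‑en‑1‑yl)cyclohexa‑1(6),2‑dien‑1‑yl]oxy(trimethyl)silane (racemic) | C[Si](C)(C)OC1=C(CC=C(C)C)C(c2cc3c(OCOC)cc(OCOC)c(C(C)(C)C=C)c3o2)CC(OCOC)=C1
F9 | step 12 | [3‑Bzf‑5‑(methoxymethoxy)‑2‑(3‑methylbut‑2‑en‑1‑yl)phenoxy](trimethyl)silane | C[Si](C)(C)Oc1cc(OCOC)cc(c1CC=C(C)C)-c1cc2c(OCOC)cc(OCOC)c(C(C)(C)C=C)c2o1
F0 | step 14 | none | none
A1 | alternative 1 | 2‑[3‑methoxy‑2‑(3‑methylbut‑2‑en‑1‑yl)‑5‑{[tri(propan‑2‑yl)silyl]oxy}phenyl]‑7‑(2‑methylbut‑3‑en‑2‑yl)‑1‑benzofuran‑4,6‑diol | C=CC(C)(C)c1c(O)cc(O)c2cc(-c3cc(O[Si](C(C)C)(C(C)C)C(C)C)cc(OC)c3CC=C(C)C)oc12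
A2 | alternative 1 | 5‑{2‑[5‑(3‑methoxy‑2‑(3‑methylbut‑2‑en‑1‑yl)‑5‑{[tri(propan‑2‑yl)silyl]oxy}phenyl)furan‑2‑yl]‑3,3‑dimethylpent‑4‑enoyl}‑2,2‑dimethyl‑1,3‑dioxane‑4,6‑dione (racemic) | CC1(C)OC(=O)C(C(=O)C(c2ccc(o2)-c2cc(O[Si](C(C)C)(C(C)C)C(C)C)cc(OC)c2CC=C(C)C)C(C)(C)C=C)C(=O)O1
A3 | alternative 1 | 4‑[5‑(3‑methoxy‑2‑(3‑methylbut‑2‑en‑1‑yl)‑5‑{[tri(propan‑2‑yl)silyl]oxy}phenyl)furan‑2‑yl]‑5,5‑dimethylhepta‑1,6‑diene‑1,3‑dione (acylketene, racemic) | O=C=CC(=O)C(c1ccc(o1)-c1cc(O[Si](C(C)C)(C(C)C)C(C)C)cc(OC)c1CC=C(C)C)C(C)(C)C=C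
A4 | alternative 2 | methyl trans‑2‑[3‑methoxy‑2‑(3‑methylbut‑2‑en‑1‑yl)‑5‑(prop‑2‑en‑1‑yloxy)phenyl]‑7‑(2‑methylbut‑3‑en‑2‑yl)‑4,6‑bis(prop‑2‑en‑1‑yloxy)‑2,3‑dihydro‑1‑benzofuran‑3‑carboxylate (racemic, relative configuration drawn) | COC(=O)[C@@H]1[C@@H](c2cc(OCC=C)cc(OC)c2CC=C(C)C)Oc2c(C(C)(C)C=C)c(OCC=C)cc(OCC=C)c21
A5 | alternative 2 | 2‑[3‑methoxy‑2‑(3‑methylbut‑2‑en‑1‑yl)‑5‑(prop‑2‑en‑1‑yloxy)phenyl]‑8‑(2‑methylbut‑3‑en‑2‑yl)‑5,7‑bis(prop‑2‑en‑1‑yloxy)‑2,3‑dihydro‑4H‑chromen‑4‑one (racemic) | O=C1CC(c2cc(OCC=C)cc(OC)c2CC=C(C)C)Oc2c(C(C)(C)C=C)c(OCC=C)cc(OCC=C)c12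
A6 | alternative 3 | 2‑[3‑methoxy‑2‑(3‑methylbut‑2‑en‑1‑yl)‑5‑{[tri(propan‑2‑yl)silyl]oxy}phenyl]‑7‑(2‑methylbut‑3‑en‑2‑yl)‑4,6‑bis{[tri(propan‑2‑yl)silyl]oxy}‑1‑benzofuran | C=CC(C)(C)c1c(O[Si](C(C)C)(C(C)C)C(C)C)cc(O[Si](C(C)C)(C(C)C)C(C)C)c2cc(-c3cc(O[Si](C(C)C)(C(C)C)C(C)C)cc(OC)c3CC=C(C)C)oc12
A7 | alternative 3 | 2‑[(E)‑2‑(3‑methoxy‑2‑(3‑methylbut‑2‑en‑1‑yl)‑5‑{[tri(propan‑2‑yl)silyl]oxy}phenyl)ethenyl]‑6‑(2‑methylbut‑3‑en‑2‑yl)‑3,5‑bis{[tri(propan‑2‑yl)silyl]oxy}phenol | Oc1c(C(C)(C)C=C)c(O[Si](C(C)C)(C(C)C)C(C)C)cc(O[Si](C(C)C)(C(C)C)C(C)C)c1/C=C/c1cc(O[Si](C(C)C)(C(C)C)C(C)C)cc(OC)c1CC=C(C)C
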